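I decided to count reagent before trusting any fitted curve, and I first asked which setting the single product at the end of these flasks depended on.

| setting | birch | maple | cedar | theta | epsilon | gamma |
|---|---|---|---|---|---|---|
| substrate | 0.12 M | 0.50 M | 0.25 M | 0.25 M | 0.25 M | 0.25 M |
| reagent | 0.263 M | 0.263 M | 0.13 M | 0.263 M | 0.263 M | 0.263 M |
| temperature | 75 °C | 110 °C | 75 °C | 110 °C | 80 °C | 140 °C |
| remark | run made earlier | run made earlier | run made earlier |  |  |  |
| time |  |  |  | 8.0 h | 8.0 h | 8.0 h |

- birch (time / h: single product / %, substrate / %): 5.00: 26.5, 28.9; 8.00: 25.6, 19.1; 15.0: 14.1, 10.2; 25.0: 10.9, 5.2; 30.0: 8.0, 3.8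
- maple (time / h: single product / %, substrate / %): 0.417: 19.7, 50.7; 0.667: 18.9, 49.1; 1.00: 20.6, 46.8; 2.00: 21.5, 46.6; 3.00: 19.0, 46.6; 5.00: 20.3, 45.9
- cedar (time / h: single product / %, substrate / %): 6.00: 22.7, 53.9; 12.0: 22.2, 43.4; 15.0: 23.3, 37.6; 25.0: 23.9, 34.1; 30.0: 22.5, 33.8

(readings scatter by 1 percentage point)

- a reading or a percentage of single product counts all its forms, free or not

- the flask that comes out highest in amount of single product, in percent of the substrate charged, or "all alike" when all lie within 1.5 percentage points (theta / epsilon / gamma / all alike)
- single product at the end, in percent of the substrate charged, theta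
- single product at the end, in percent of the substrate charged, epsilon
- single product at the end, in percent of the substrate charged, gamma

Time mattered little at 110 °C: maple read 19.7% at 0.417 h and 20.3% at 5.00 h, a change within the scatter of 1 percentage point. Temperature looked to matter modestly: cedar and maple, with nearly the same reagent per substrate though not the same charges, gave last readings of 22.5% and 20.3% at 75 °C and 110 °C. The number to know well was the reagent budget, the charge of reagent as a fraction of the charge of substrate, 1.05 in theta, the allowance of a limiting reagent; birch, with 2.19, fell to 8.0% by 30.0 h.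

I then reckoned the stop crudely. Each single product costs one reagent and each substrate carried past it costs two, and I let the second step run 2 times as fast per unit, so a fraction a of substrate untouched by reagent leaves a minus a squared as product. Setting the reagent spent equal to the budget gave a = 0.359 and 23.0% for theta, and the same reckoning gave 23.6% for maple. Shifting the maple reading by that difference, I committed to 19.7% for theta and about the same for gamma. For epsilon I took birch, with the same reagent charge, at 25.6% after 8.00 h, which put epsilon highest.

The forecast named epsilon, with 15%, 25% and 14% for theta, epsilon and gamma, holding that “theta runs well past the maximum until reagent is exhausted”.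

The flasks gave 21.0% for theta, 24.9% for epsilon and 20.0% for gamma, so epsilon stood highest.

    substrate + reagent → single product + by-product (k = 4.10 × 10⁻⁴ M⁻¹ s⁻¹, Ea = 61.0 kJ mol⁻¹)
    reagent + single product → bis adduct + by-product (k = 5.00 × 10⁻⁴ M⁻¹ s⁻¹, Ea = 70.0 kJ mol⁻¹)
    substrate ⇌ dormant form (K = 0.700, k = 2.10 × 10⁻⁵ s⁻¹, Ea = 125 kJ mol⁻¹, ΔH = −29.0 kJ mol⁻¹)
    single product ⇌ isomer of the product (K = 0.230, k = 2.90 × 10⁻⁵ s⁻¹, Ea = 128 kJ mol⁻¹, ΔH = 2.00 kJ mol⁻¹)
    crystals ⇌ single product, rate k5*(cs5 - [single product]) while solid is left; crystals form when [single product] > cs5 (solubility = 0.210 M, k = 0.0110 s⁻¹)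
    (constants at 80 °C)

Theta kept 0.00892% of its reagent at 8.00 h, and its single product, isomer of the product and doubled bis adduct add up to 1.05 of the charge, against the budget of 1.05. The neighbour of epsilon charged with 1.0 M of substrate has a budget of 0.263; its 15.8% of single product, 3.56% of isomer of the product and doubled 3.46% of bis adduct add up to 0.263, and 52% of its charge stood as substrate.

The runs stem from a simulated flask with constants of no real substance; noise was put on by code.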